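**Strategy.** The seven-membered ring is cut on both sides of its C2–C3 unit (bicyclo[5.3.0]decane numbering: C1 quaternary, C2 acetoxy carbon, C3 and C4 epoxide carbons). The precursor is a cyclopentane with an exocyclic methylene (future C1 and its methyl) and a 3-oxobutyl chain (C4–C6). In one flask, iron-hydride hydrogen-atom transfer makes the tertiary C1 radical, which adds to vinyltriphenylphosphonium bromide (C1–C2), and the derived ylide closes onto the methyl ketone (C3=C4): a radical Schweizer annulation that forges the quaternary centre and the cycloheptene together. Oxygen at C2–C4 is then relayed from an α-face epoxidation; the dienol side chain is finished last.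

Key step: step 5

Remark: bicyclic compounds are named with bicyclo[5.3.0]decane locants (C1 quaternary ring-fusion carbon, C2–C6 the rest of the seven-membered ring, C7 ring-fusion CH, C8 the side-chain carbon); β is the face of the C1 methyl group, α the opposite face; all bicycles are trans-fused (7αH).

Step 1
Reactants: 1 ethyl but-2-ynoate
Product: 2 ethyl (2Z)-3-iodobut-2-enoate
Conditions: NaI, AcOH, 115 °C
Reagents that add atoms: sodium iodide, [Na+].[I-]
Why: Anti-hydroiodination of the ynoate (conjugate addition of iodide, then protonation) should place iodine cis to the ester, which fixes the later Z geometry of the trisubstituted side-chain alkene.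

Step 2
Reactants: 2 ethyl (2Z)-3-iodobut-2-enoate; 3 cyclopent-2-en-1-one
Product: 5 ethyl (2Z)-3-[(1R)-3-(trimethylsilyloxy)cyclopent-2-en-1-yl]but-2-enoate, via alkenylzinc iodide 4 (not isolated)
Conditions: Zn dust, THF, 25 °C; then 3, Me3SiCl, [RhCl((R)-binap)]2 (cat.), THF, 20 °C
Reagents that add atoms: cyclopent-2-en-1-one (3), O=C1C=CCC1; chlorotrimethylsilane, C[Si](C)(C)Cl
Why: Zinc insertion should give the ester-chelated (Z)-alkenylzinc reagent, and rhodium/binap-catalysed asymmetric 1,4-addition with silyl trapping should transfer it with retention, (R)-binap directing it to the enone face that gives the (R) centre (future C8) while the silyl enol ether fixes the enolate regiochemistry.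

Step 3
Reactants: 5 ethyl (2Z)-3-[(1R)-3-(trimethylsilyloxy)cyclopent-2-en-1-yl]but-2-enoate; 6 2-(2-bromoethyl)-2-methyl-1,3-dioxolane
Product: 8 ethyl (2Z)-3-{(1R,2S)-2-[2-(2-methyl-1,3-dioxolan-2-yl)ethyl]-3-oxocyclopentyl}but-2-enoate, via ammonium enolate 7 (not isolated)
Conditions: BnMe3NF, 4 Å MS, THF, 0 °C → rt
Reagents that add atoms: 2-(2-bromoethyl)-2-methyl-1,3-dioxolane (6), CC1(CCBr)OCCO1
Why: Fluoride should unmask the regiodefined enolate, which is alkylated by the primary bromide anti to the neighbouring alkenyl group (trans, also the thermodynamic epimer), setting future C7.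

Step 4
Reactants: 8 ethyl (2Z)-3-{(1R,2S)-2-[2-(2-methyl-1,3-dioxolan-2-yl)ethyl]-3-oxocyclopentyl}but-2-enoate
Product: 10 ethyl (2Z)-3-[(1R,2S)-3-methylidene-2-(3-oxobutyl)cyclopentyl]but-2-enoate, via ketal alkene 9 (not isolated)
Conditions: Ph3PCH3Br, KOtBu, THF, 0 °C → rt; then 1 M HCl, THF, rt
Reagents that add atoms: methyltriphenylphosphonium bromide, C[P+](c1ccccc1)(c1ccccc1)c1ccccc1.[Br-]; water, O
Why: Wittig methylenation of the ring ketone (the ester is inert) followed by mild acid hydrolysis of the dioxolane in the work-up should give the methylene ketone with the trans arrangement intact.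

Step 5
Reactants: 10 ethyl (2Z)-3-[(1R,2S)-3-methylidene-2-(3-oxobutyl)cyclopentyl]but-2-enoate; 11 vinyltriphenylphosphonium bromide
Product: 14 ethyl (2Z)-3-(1β,4-dimethyl-7αH-bicyclo[5.3.0]dec-3-en-8α-yl)but-2-enoate, via phosphonium salt 12 (not isolated), via phosphorus ylide 13 (not isolated)
Conditions: Fe(acac)3 (cat.), PhSiH3, EtOH, 60 °C; solvent exchange; then KHMDS, THF, −78 °C → rt (one flask)
Reagents that add atoms: vinyltriphenylphosphonium bromide (11), C=C[P+](c1ccccc1)(c1ccccc1)c1ccccc1.[Br-]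
Why: Proposed new method: Fe–H hydrogen-atom transfer to the 1,1-disubstituted alkene of 10 (the electron-poor trisubstituted enoate is a poor partner) should give the tertiary C1 radical, which adds to the cationic vinylphosphonium acceptor (C1–C2 bond); the α-phosphonio radical is reduced by Fe(acac)2 to the ylide, which ethanol holds as salt 12, and KHMDS regenerates ylide 13 for an intramolecular Wittig reaction with the methyl ketone (C3=C4 bond). The closest known reaction types are the iron-mediated Giese addition of alkene-derived radicals to electron-poor alkenes and the Schweizer annulation, in which a carbanion adds to vinyltriphenylphosphonium bromide and the ylide closes onto a carbonyl group; a hydrogen-atom-transfer radical has not been used as the nucleophile of that annulation. The seven-membered ring closes by C=C formation through an oxaphosphetane (intramolecular Wittig closure to a cycloheptene), the first bond being intermolecular. The only new stereocentre, quaternary C1, is controlled by the adjacent C7 substituent: the acceptor should approach the planar radical anti to the 3-oxobutyl group, placing C2 trans to it (trans ring fusion, methyl β). The step needs the radical to add to the acceptor faster than to its own ketone (5-exo), which a modest excess of the cationic acceptor and the reversibility of the ketone addition should secure, and needs ylide formation without γ-deprotonation of the enoate, which the higher acidity of the phosphonium α-CH2 and one equivalent of base at low temperature should secure.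

Step 6
Reactants: 14 ethyl (2Z)-3-(1β,4-dimethyl-7αH-bicyclo[5.3.0]dec-3-en-8α-yl)but-2-enoate
Product: 15 ethyl (2Z)-3-(3α,4α-epoxy-1β,4β-dimethyl-7αH-bicyclo[5.3.0]decan-8α-yl)but-2-enoate
Conditions: mCPBA, NaHCO3, CH2Cl2, 0 °C
Reagents that add atoms: 3-chloroperoxybenzoic acid, OOC(=O)c1cccc(Cl)c1
Why: Prilezhaev epoxidation of the only electron-rich alkene should occur anti to the β-axial homoallylic C1 methyl group, giving the 3α,4α-epoxide and setting C4.

Step 7
Reactants: 15 ethyl (2Z)-3-(3α,4α-epoxy-1β,4β-dimethyl-7αH-bicyclo[5.3.0]decan-8α-yl)but-2-enoate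
Product: 18 ethyl (2Z)-3-(4α-hydroxy-1β,4β-dimethyl-7αH-bicyclo[5.3.0]dec-2-en-8α-yl)but-2-enoate, via hydroxy selenide 16 (not isolated), via selenoxide 17 (not isolated)
Conditions: PhSeSePh, NaBH4, EtOH, 25 → 70 °C; then H2O2, THF, 0 °C → rt
Reagents that add atoms: none
Why: Selenolate should open the epoxide at the less substituted C3 with inversion (trans-diaxial SN2), and selenoxide syn-elimination can only run towards C2 because C4 bears no hydrogen, leaving the 4α-hydroxyl centre untouched.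

Step 8
Reactants: 18 ethyl (2Z)-3-(4α-hydroxy-1β,4β-dimethyl-7αH-bicyclo[5.3.0]dec-2-en-8α-yl)but-2-enoate
Product: 19 ethyl (2Z)-3-(2α-hydroxy-1β,4-dimethyl-7αH-bicyclo[5.3.0]dec-3-en-8α-yl)but-2-enoate
Conditions: Ph3SiOReO3 (cat.), Et2O, −50 → 0 °C
Reagents that add atoms: none
Why: Oxorhenium-catalysed 1,3-transposition of the allylic alcohol through a cyclic perrhenate ester ([3,3]) should move oxygen suprafacially from C4 to C2 within the ring, so the C2 carbinol is α, driven by formation of the trisubstituted C3=C4 alkene.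

Step 9
Reactants: 19 ethyl (2Z)-3-(2α-hydroxy-1β,4-dimethyl-7αH-bicyclo[5.3.0]dec-3-en-8α-yl)but-2-enoate
Product: 20 ethyl (2Z)-3-(3α,4α-epoxy-2α-hydroxy-1β,4β-dimethyl-7αH-bicyclo[5.3.0]decan-8α-yl)but-2-enoate
Conditions: VO(acac)2 (cat.), t-BuOOH, CH2Cl2, 0 °C → rt
Reagents that add atoms: tert-butyl hydroperoxide, CC(C)(C)OO
Why: Hydroxyl-directed vanadium-catalysed epoxidation of the cyclic allylic alcohol should deliver oxygen syn to the C2 hydroxyl, setting C3 and C4 (α-epoxide) while the enoate stays untouched.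

Step 10
Reactants: 20 ethyl (2Z)-3-(3α,4α-epoxy-2α-hydroxy-1β,4β-dimethyl-7αH-bicyclo[5.3.0]decan-8α-yl)but-2-enoate
Product: 21 (2Z)-3-(3α,4α-epoxy-2α-hydroxy-1β,4β-dimethyl-7αH-bicyclo[5.3.0]decan-8α-yl)but-2-en-1-ol
Conditions: i-Bu2AlH, CH2Cl2, −78 °C
Reagents that add atoms: none
Why: 1,2-Reduction of the conjugated ester by the aluminium hydride at low temperature should give the (Z)-allylic alcohol without opening the trisubstituted epoxide.

Step 11
Reactants: 21 (2Z)-3-(3α,4α-epoxy-2α-hydroxy-1β,4β-dimethyl-7αH-bicyclo[5.3.0]decan-8α-yl)but-2-en-1-ol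
Product: 22 (2Z)-3-(3α,4α-epoxy-2α-hydroxy-1β,4β-dimethyl-7αH-bicyclo[5.3.0]decan-8α-yl)but-2-enal
Conditions: MnO2, CH2Cl2, rt
Reagents that add atoms: none
Why: MnO2 should oxidise only the primary allylic alcohol, leaving the saturated secondary hydroxyl and the Z geometry in place.

Step 12
Reactants: 23 2,2-dimethyloxirane; 24 triphenylphosphine hydrobromide
Product: 25 (2-hydroxy-2-methylpropyl)triphenylphosphonium bromide
Conditions: MeCN, 80 °C
Reagents that add atoms: triphenylphosphine hydrobromide (24), [PH+](c1ccccc1)(c1ccccc1)c1ccccc1.[Br-]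
Why: Acid-assisted SN2 opening of the epoxide at its unsubstituted carbon by triphenylphosphine should give the β-hydroxyalkylphosphonium salt.

Step 13
Reactants: 22 (2Z)-3-(3α,4α-epoxy-2α-hydroxy-1β,4β-dimethyl-7αH-bicyclo[5.3.0]decan-8α-yl)but-2-enal; 25 (2-hydroxy-2-methylpropyl)triphenylphosphonium bromide
Product: 27 (3E,5Z)-6-(3α,4α-epoxy-2α-hydroxy-1β,4β-dimethyl-7αH-bicyclo[5.3.0]decan-8α-yl)-2-methylhepta-3,5-dien-2-ol, via oxido ylide 26 (not isolated)
Conditions: 25, n-BuLi, THF, −78 → 0 °C; then 22, −78 °C → rt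
Reagents that add atoms: (2-hydroxy-2-methylpropyl)triphenylphosphonium bromide (25), CC(C)(O)C[P+](c1ccccc1)(c1ccccc1)c1ccccc1.[Br-]
Why: Wittig olefination with the β-oxido ylide, a reagent class that favours (E)-allylic alcohols, should form the disubstituted alkene and bring in the tertiary carbinol at once, excess ylide covering the free C2 hydroxyl (a cis-epoxy alcohol, so no Payne migration).

Step 14
Reactants: 27 (3E,5Z)-6-(3α,4α-epoxy-2α-hydroxy-1β,4β-dimethyl-7αH-bicyclo[5.3.0]decan-8α-yl)-2-methylhepta-3,5-dien-2-ol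
Product: 28 2α-acetoxy-3α,4α-epoxy-8α-[(2Z,4E)-6-hydroxy-6-methylhepta-2,4-dien-2-yl]-1β,4β-dimethyl-7αH-bicyclo[5.3.0]decane (CNP0265175.1)
Conditions: Ac2O, pyridine, DMAP (cat.), CH2Cl2, 0 °C
Reagents that add atoms: acetic anhydride, CC(=O)OC(C)=O
Why: Acylation should take the secondary hydroxyl in preference to the tertiary allylic one, giving the target.

**Compound list**

1 | ethyl but-2-ynoate | CC#CC(=O)OCC | starting material
2 | ethyl (2Z)-3-iodobut-2-enoate | CCOC(=O)/C=C(/C)I | intermediate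
3 | cyclopent-2-en-1-one | O=C1C=CCC1 | starting material
4 | [(2Z)-4-ethoxy-4-oxobut-2-en-2-yl]zinc iodide | CCOC(=O)/C=C(/C)[Zn]I | intermediate (not isolated)
5 | ethyl (2Z)-3-[(1R)-3-(trimethylsilyloxy)cyclopent-2-en-1-yl]but-2-enoate | C[Si](C)(C)OC1=C[C@H](/C(C)=C\C(=O)OCC)CC1 | intermediate
6 | 2-(2-bromoethyl)-2-methyl-1,3-dioxolane | CC1(CCBr)OCCO1 | starting material
7 | benzyltrimethylammonium (3R)-3-[(2Z)-4-ethoxy-4-oxobut-2-en-2-yl]cyclopent-1-en-1-olate | C[N+](C)(C)Cc1ccccc1.[O-]C1=C[C@H](/C(C)=C\C(=O)OCC)CC1 | intermediate (not isolated)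
8 | ethyl (2Z)-3-{(1R,2S)-2-[2-(2-methyl-1,3-dioxolan-2-yl)ethyl]-3-oxocyclopentyl}but-2-enoate | CC1(OCCO1)CC[C@H]2[C@H](/C(C)=C\C(=O)OCC)CCC2=O | intermediate
9 | ethyl (2Z)-3-{(1R,2S)-3-methylidene-2-[2-(2-methyl-1,3-dioxolan-2-yl)ethyl]cyclopentyl}but-2-enoate | CC1(OCCO1)CC[C@H]2[C@H](/C(C)=C\C(=O)OCC)CCC2=C | intermediate (not isolated)
10 | ethyl (2Z)-3-[(1R,2S)-3-methylidene-2-(3-oxobutyl)cyclopentyl]but-2-enoate | CC(=O)CC[C@H]1[C@H](/C(C)=C\C(=O)OCC)CCC1=C | intermediate
11 | vinyltriphenylphosphonium bromide | C=C[P+](c1ccccc1)(c1ccccc1)c1ccccc1.[Br-] | starting material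
12 | {2-[(1R,2S,3R)-3-[(2Z)-4-ethoxy-4-oxobut-2-en-2-yl]-1-methyl-2-(3-oxobutyl)cyclopentyl]ethyl}triphenylphosphonium bromide | CC(=O)CC[C@H]1[C@H](/C(C)=C\C(=O)OCC)CC[C@]1(C)CC[P+](c1ccccc1)(c1ccccc1)c1ccccc1.[Br-] | intermediate (not isolated)
13 | ylide of 12 (P=CH at the carbon next to phosphorus) | CC(=O)CC[C@H]1[C@H](/C(C)=C\C(=O)OCC)CC[C@]1(C)CC=P(c1ccccc1)(c1ccccc1)c1ccccc1 | intermediate (not isolated)
14 | ethyl (2Z)-3-(1β,4-dimethyl-7αH-bicyclo[5.3.0]dec-3-en-8α-yl)but-2-enoate | C1C=C(C)CC[C@H]2[C@H](/C(C)=C\C(=O)OCC)CC[C@]12C | intermediate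
15 | ethyl (2Z)-3-(3α,4α-epoxy-1β,4β-dimethyl-7αH-bicyclo[5.3.0]decan-8α-yl)but-2-enoate | C1[C@@H]2O[C@]2(C)CC[C@H]2[C@H](/C(C)=C\C(=O)OCC)CC[C@]12C | intermediate
16 | ethyl (2Z)-3-[4α-hydroxy-1β,4β-dimethyl-3β-(phenylselanyl)-7αH-bicyclo[5.3.0]decan-8α-yl]but-2-enoate | C1[C@@H]([Se]c3ccccc3)[C@@](O)(C)CC[C@H]2[C@H](/C(C)=C\C(=O)OCC)CC[C@]12C | intermediate (not isolated)
17 | selenoxide of 16 | C1[C@@H]([Se](=O)c3ccccc3)[C@@](O)(C)CC[C@H]2[C@H](/C(C)=C\C(=O)OCC)CC[C@]12C | intermediate (not isolated)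
18 | ethyl (2Z)-3-(4α-hydroxy-1β,4β-dimethyl-7αH-bicyclo[5.3.0]dec-2-en-8α-yl)but-2-enoate | C1=C[C@@](O)(C)CC[C@H]2[C@H](/C(C)=C\C(=O)OCC)CC[C@]12C | intermediate
19 | ethyl (2Z)-3-(2α-hydroxy-1β,4-dimethyl-7αH-bicyclo[5.3.0]dec-3-en-8α-yl)but-2-enoate | O[C@@H]1C=C(C)CC[C@H]2[C@H](/C(C)=C\C(=O)OCC)CC[C@]12C | intermediate
20 | ethyl (2Z)-3-(3α,4α-epoxy-2α-hydroxy-1β,4β-dimethyl-7αH-bicyclo[5.3.0]decan-8α-yl)but-2-enoate | O[C@@H]1[C@@H]2O[C@]2(C)CC[C@H]2[C@H](/C(C)=C\C(=O)OCC)CC[C@]12C | intermediate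
21 | (2Z)-3-(3α,4α-epoxy-2α-hydroxy-1β,4β-dimethyl-7αH-bicyclo[5.3.0]decan-8α-yl)but-2-en-1-ol | O[C@@H]1[C@@H]2O[C@]2(C)CC[C@H]2[C@H](/C(C)=C\CO)CC[C@]12C | intermediate
22 | (2Z)-3-(3α,4α-epoxy-2α-hydroxy-1β,4β-dimethyl-7αH-bicyclo[5.3.0]decan-8α-yl)but-2-enal | O[C@@H]1[C@@H]2O[C@]2(C)CC[C@H]2[C@H](/C(C)=C\C=O)CC[C@]12C | intermediate
23 | 2,2-dimethyloxirane | CC1(C)CO1 | starting material
24 | triphenylphosphine hydrobromide | [PH+](c1ccccc1)(c1ccccc1)c1ccccc1.[Br-] | starting material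
25 | (2-hydroxy-2-methylpropyl)triphenylphosphonium bromide | CC(C)(O)C[P+](c1ccccc1)(c1ccccc1)c1ccccc1.[Br-] | intermediate
26 | lithium 2-methyl-1-(triphenyl-λ5-phosphanylidene)propan-2-olate | CC(C)([O-])C=P(c1ccccc1)(c1ccccc1)c1ccccc1.[Li+] | intermediate (not isolated)
27 | (3E,5Z)-6-(3α,4α-epoxy-2α-hydroxy-1β,4β-dimethyl-7αH-bicyclo[5.3.0]decan-8α-yl)-2-methylhepta-3,5-dien-2-ol | O[C@@H]1[C@@H]2O[C@]2(C)CC[C@H]2[C@H](/C(C)=C\C=C\C(C)(C)O)CC[C@]12C | intermediate
28 | 2α-acetoxy-3α,4α-epoxy-8α-[(2Z,4E)-6-hydroxy-6-methylhepta-2,4-dien-2-yl]-1β,4β-dimethyl-7αH-bicyclo[5.3.0]decane (CNP0265175.1) | CC(=O)O[C@@H]1[C@@H]2O[C@]2(C)CC[C@H]2[C@H](/C(C)=C\C=C\C(C)(C)O)CC[C@]12C | target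

**Step count.** 14 steps in total; longest linear sequence 13 steps (steps 1–11, 13 and 14; step 12 is the side branch).

**Steps most likely to fail**

Step 5 (proposed new method). The tertiary radical may cyclise onto its own ketone (5-exo) or be reduced before it meets the acceptor, and the ylide stage may lose material to enolisation of the methyl ketone. The fallback uses documented reactions and starts from 8. Methylenation without the acidic work-up gives ketal alkene 9, which is isolated. Iron-mediated Giese addition (Fe(acac)3, PhSiH3, EtOH) to phenyl vinyl sulfone, a documented acceptor class, should give ethyl (2Z)-3-{(1R,2S,3R)-3-methyl-2-[2-(2-methyl-1,3-dioxolan-2-yl)ethyl]-3-[2-(phenylsulfonyl)ethyl]cyclopentyl}but-2-enoate F1. Deprotonation α to sulfur (LDA, −78 °C) and oxidative desulfonylation (MoO5·py·HMPA) should give the aldehyde ethyl (2Z)-3-{(1R,2S,3R)-3-methyl-2-[2-(2-methyl-1,3-dioxolan-2-yl)ethyl]-3-(2-oxoethyl)cyclopentyl}but-2-enoate F2. PPTS in aqueous acetone then frees the keto aldehyde ethyl (2Z)-3-[(1R,2S,3R)-3-methyl-2-(3-oxobutyl)-3-(2-oxoethyl)cyclopentyl]but-2-enoate F3. Intramolecular McMurry coupling (TiCl3(DME)1.5, Zn–Cu, DME, reflux) closes C3=C4 and returns to 14.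

Step 7. Selenolate must enter at C3 syn to the axial C1 methyl group, so opening may be slow, and reversible conjugate addition of selenolate to the enoate may erode its Z geometry. The fallback replaces the oxygen relay of steps 6–8 by C–H oxidation and inversion, starting from 14. Allylic oxidation at C2, the methylene next to the alkene CH (Rh2(cap)4 cat., t-BuOOH), should give the enone ethyl (2Z)-3-(1β,4-dimethyl-2-oxo-7αH-bicyclo[5.3.0]dec-3-en-8α-yl)but-2-enoate F4. Luche reduction (NaBH4, CeCl3·7H2O), with hydride arriving anti to the methyl group, should give the 2β-alcohol ethyl (2Z)-3-(2β-hydroxy-1β,4-dimethyl-7αH-bicyclo[5.3.0]dec-3-en-8α-yl)but-2-enoate F5. Mitsunobu inversion (4-nitrobenzoic acid, PPh3, DIAD) should give the 2α-ester ethyl (2Z)-3-[1β,4-dimethyl-2α-(4-nitrobenzoyloxy)-7αH-bicyclo[5.3.0]dec-3-en-8α-yl]but-2-enoate F6. Ethanolysis (K2CO3, EtOH) then returns to 19.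

Step 3. Proton transfer between enolate and product, and polyalkylation, may outrun the slow alkylation by an unactivated primary bromide. The fallback starts from 5. Mukaiyama–Michael addition to but-3-en-2-one (TiCl4, CH2Cl2, −78 °C) should give the diketone ethyl (2Z)-3-[(1R,2S)-3-oxo-2-(3-oxobutyl)cyclopentyl]but-2-enoate F7. Chemoselective dioxolane formation at the unhindered methyl ketone (Me3SiOCH2CH2OSiMe3, Me3SiOTf cat., −78 °C) then returns to 8.

Further compounds
F1 | step 5 | ethyl (2Z)-3-{(1R,2S,3R)-3-methyl-2-[2-(2-methyl-1,3-dioxolan-2-yl)ethyl]-3-[2-(phenylsulfonyl)ethyl]cyclopentyl}but-2-enoate | CC1(OCCO1)CC[C@H]2[C@H](/C(C)=C\C(=O)OCC)CC[C@]2(C)CCS(=O)(=O)c1ccccc1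
F2 | step 5 | ethyl (2Z)-3-{(1R,2S,3R)-3-methyl-2-[2-(2-methyl-1,3-dioxolan-2-yl)ethyl]-3-(2-oxoethyl)cyclopentyl}but-2-enoate | CC1(OCCO1)CC[C@H]2[C@H](/C(C)=C\C(=O)OCC)CC[C@]2(C)CC=O
F3 | step 5 | ethyl (2Z)-3-[(1R,2S,3R)-3-methyl-2-(3-oxobutyl)-3-(2-oxoethyl)cyclopentyl]but-2-enoate | CC(=O)CC[C@H]1[C@H](/C(C)=C\C(=O)OCC)CC[C@]1(C)CC=O
F4 | step 7 | ethyl (2Z)-3-(1β,4-dimethyl-2-oxo-7αH-bicyclo[5.3.0]dec-3-en-8α-yl)but-2-enoate | O=C1C=C(C)CC[C@H]2[C@H](/C(C)=C\C(=O)OCC)CC[C@]12C
F5 | step 7 | ethyl (2Z)-3-(2β-hydroxy-1β,4-dimethyl-7αH-bicyclo[5.3.0]dec-3-en-8α-yl)but-2-enoate | O[C@H]1C=C(C)CC[C@H]2[C@H](/C(C)=C\C(=O)OCC)CC[C@]12C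
F6 | step 7 | ethyl (2Z)-3-[1β,4-dimethyl-2α-(4-nitrobenzoyloxy)-7αH-bicyclo[5.3.0]dec-3-en-8α-yl]but-2-enoate | O=C(O[C@@H]1C=C(C)CC[C@H]2[C@H](/C(C)=C\C(=O)OCC)CC[C@]12C)c1ccc(cc1)[N+](=O)[O-]
F7 | step 3 | ethyl (2Z)-3-[(1R,2S)-3-oxo-2-(3-oxobutyl)cyclopentyl]but-2-enoate | CC(=O)CC[C@H]1[C@H](/C(C)=C\C(=O)OCC)CCC1=O
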